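**Retrosynthetic overview**

1. The last skeletal bond is the depside ester between the C1 carboxyl of ring A and O4 of ring B. Ring B is bought as methyl atratate and used as its benzyl ester; ring A is carried as an allyl ester with its CH2OH as a benzyl ether, and both benzyl groups leave in the final step.
2. The feature the plan rests on: in ring A the contiguous carbons C6(CH3)–C1(CO2R)–C2(OCH3)–C3(CH2O) are already present as C6–C5–C4–C3 of a 4-methoxy-6-methyl-2-pyrone-5-carboxylate. Only C4(OCH3) and C5(H) are missing, and 1,1-dimethoxyethene supplies exactly these two atoms.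
3. Ring A is therefore made from the pyrone ring by an inverse-demand [4+2] cycloaddition (new bonds ring A C5–C6 and C3–C4), extrusion of CO2 and loss of methanol.
4. The pyrone comes from allyl acetoacetate and 2-(benzyloxymethyl)malonyl dichloride (bonds C4–C5 and O1–C2 of the pyrone), followed by O4-methylation. Ring order: pyrone first, ring A from it; ring B is never built.

Key step: step 6

Remark: the target has no stereocentre. The bridged cycloadduct 10 is the only chiral species on the route; it forms as a racemate (one enantiomer is drawn in the list) and is not isolated. Equivalents and temperatures are planning values.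

**Route**

Step 1
Reactants: 1 di-tert-butyl malonate; 2 benzyl chloromethyl ether
Product: 3 di-tert-butyl 2-(benzyloxymethyl)malonate
Conditions: NaH (1.0 equiv), 1 (1.3 equiv), THF, 0 °C; then 2 (1.0 equiv), 0 °C to rt
Reagents that add atoms: none
Why: Malonate alkylation (SN2 of the sodium enolate on the reactive α-chloro ether); the excess of malonate should suppress dialkylation.

Step 2
Reactants: 3 di-tert-butyl 2-(benzyloxymethyl)malonate
Product: 4 2-(benzyloxymethyl)malonic acid
Conditions: TFA/CH2Cl2 (1:2), rt; evaporate below 30 °C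
Reagents that add atoms: none
Why: Acidolysis of tert-butyl esters (loss of isobutene) frees the diacid without base, so the β-benzyloxy group cannot be lost by E1cB elimination as it could during saponification; the benzyl ether is stable to TFA at rt.

Step 3
Reactants: 4 2-(benzyloxymethyl)malonic acid
Product: 5 2-(benzyloxymethyl)malonyl dichloride
Conditions: (COCl)2 (2.5 equiv), DMF (cat.), CH2Cl2, 0 °C to rt; evaporate, use crude
Reagents that add atoms: oxalyl chloride, ClC(=O)C(Cl)=O
Why: Standard acid chloride formation through the Vilsmeier-type chloroiminium species; full removal of oxalyl chloride before step 4 avoids its reaction with the keto ester.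

Step 4
Reactants: 5 2-(benzyloxymethyl)malonyl dichloride; 6 allyl acetoacetate
Product: 7 allyl 3-(benzyloxymethyl)-4-hydroxy-6-methyl-2-oxo-2H-pyran-5-carboxylate
Conditions: CH2Cl2, 0 °C to 40 °C, slow N2 stream to remove HCl
Reagents that add atoms: none
Why: Condensation of a malonyl dichloride with a β-keto ester: C-acylation at the α-carbon of 6 and O-acylation of its enol by the two acid chloride groups close the lactone, and the product settles as the 4-hydroxy-2-pyrone hydrogen-bonded to the C5 ester.

Step 5
Reactants: 7 allyl 3-(benzyloxymethyl)-4-hydroxy-6-methyl-2-oxo-2H-pyran-5-carboxylate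
Product: 8 allyl 3-(benzyloxymethyl)-4-methoxy-6-methyl-2-oxo-2H-pyran-5-carboxylate
Conditions: Me2SO4 (1.3 equiv), K2CO3, acetone, reflux
Reagents that add atoms: dimethyl sulfate, COS(=O)(=O)OC
Why: O-alkylation of the vinylogous acid; with K2CO3 and dimethyl sulfate 4-hydroxy-2-pyrones should give mainly the 4-methoxy-2-pyrone, and any 2-methoxy-4-pyranone isomer is removed by chromatography.

Step 6
Reactants: 8 allyl 3-(benzyloxymethyl)-4-methoxy-6-methyl-2-oxo-2H-pyran-5-carboxylate; 9 1,1-dimethoxyethene
Product: 12 allyl 3-(benzyloxymethyl)-2,4-dimethoxy-6-methylbenzoate, via bicyclic lactone adduct 10 (not isolated), via dimethoxycyclohexadiene 11 (not isolated)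
Conditions: 9 (8 equiv), toluene, sealed tube, 130 °C
Reagents that add atoms: none
Why: Pyrone 8 is an electron-poor diene whose C6 is β to the C5 ester and δ to the lactone carbonyl, so the electron-rich CH2 terminus of 9 attacks C6 first and the acetal carbon closes onto C3, an inverse-electron-demand Diels-Alder reaction giving bridged lactone 10. Retro-[4+2] extrusion of CO2 from 10 gives diene 11, and 1,2-elimination of methanol from its CH2–C(OMe)2 unit aromatises it to 12; the closest known reaction type is the benzannulation of 2-pyrone carboxylates (coumalates, isodehydroacetates) with ketene acetals. Ring A is closed intermolecularly by the cycloaddition itself, both new bonds (ring A C5–C6 and C3–C4) forming in one asynchronous event onto the s-cis diene held in the pyrone, after which the lactone bridge leaves. No stereocentre survives, because the two racemic bridgehead centres of 10 are destroyed on aromatisation. Only regiochemistry has to be controlled, and pairing the nucleophilic CH2 with electrophilic C6 puts the new OMe beside the CH2OBn carbon and the new C–H beside the methyl-bearing carbon. The C4 methoxy donor and the full substitution of the diene slow the addition, hence the excess of 9 and the high temperature, while irreversible loss of CO2 drives the sequence forward.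

Step 7
Reactants: 12 allyl 3-(benzyloxymethyl)-2,4-dimethoxy-6-methylbenzoate
Product: 13 3-(benzyloxymethyl)-2,4-dimethoxy-6-methylbenzoic acid
Conditions: Pd(PPh3)4 (5 mol%), morpholine (5 equiv), THF, rt; cold aqueous citric acid work-up
Reagents that add atoms: none
Why: Tsuji-Trost deallylation: zerovalent palladium ionises the allyl–O bond and morpholine traps the π-allyl complex, so the di-ortho-substituted benzoate is cleaved at the remote allyl carbon and never has to be saponified.

Step 8
Reactants: 14 methyl 2,4-dihydroxy-3,6-dimethylbenzoate (methyl atratate)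
Product: 15 2,4-dihydroxy-3,6-dimethylbenzoic acid
Conditions: conc. H2SO4, 0 °C to rt, short contact; pour onto ice
Reagents that add atoms: water, O
Why: Acylium-ion (AAC1) hydrolysis of a di-ortho-substituted, electron-rich benzoate; this avoids hot alkali, under which β-resorcylic acids decarboxylate.

Step 9
Reactants: 15 2,4-dihydroxy-3,6-dimethylbenzoic acid
Product: 16 benzyl 2,4-dihydroxy-3,6-dimethylbenzoate
Conditions: BnBr (1.05 equiv), KHCO3 (1.1 equiv), DMF, rt
Reagents that add atoms: benzyl bromide, BrCc1ccccc1
Why: SN2 O-alkylation of the carboxylate; hydrogencarbonate ionises only the carboxylic acid, so the two phenols should stay free.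

Step 10
Reactants: 13 3-(benzyloxymethyl)-2,4-dimethoxy-6-methylbenzoic acid; 16 benzyl 2,4-dihydroxy-3,6-dimethylbenzoate
Product: 18 benzyl 4-{[3-(benzyloxymethyl)-2,4-dimethoxy-6-methylbenzoyl]oxy}-2-hydroxy-3,6-dimethylbenzoate, via acid chloride 17 (not isolated)
Conditions: 1-chloro-N,N,2-trimethylprop-1-en-1-amine (1.2 equiv), CH2Cl2, 0 °C to rt; then 16 (1.0 equiv), Et3N (2 equiv), DMAP (0.2 equiv), CH2Cl2, 0 °C to rt
Reagents that add atoms: none
Why: The chloroenamine makes the acid chloride without releasing HCl, which protects the acid-labile 2,6-dimethoxybenzyl-type ether of ring A; DMAP-catalysed acylation then takes the 4-OH of 16, which is unchelated and less hindered, while the 2-OH is held in a hydrogen bond to the ester carbonyl between two substituents.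

Step 11
Reactants: 18 benzyl 4-{[3-(benzyloxymethyl)-2,4-dimethoxy-6-methylbenzoyl]oxy}-2-hydroxy-3,6-dimethylbenzoate
Product: 19 2-hydroxy-4-{[3-(hydroxymethyl)-2,4-dimethoxy-6-methylbenzoyl]oxy}-3,6-dimethylbenzoic acid (target)
Conditions: H2 (1 atm), 10% Pd/C, EtOAc, rt; stop at full conversion
Reagents that add atoms: none
Why: Catalytic hydrogenolysis removes the benzyl ester quickly and then the benzyl ether. Cleavage is expected on the unsubstituted benzyl side, because the pentasubstituted ring A, with both positions ortho to its CH2 occupied, adsorbs poorly on the metal. A neutral solvent without added acid should spare the liberated benzylic alcohol and the aryl ester.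

**Compound list**

1 | di-tert-butyl malonate | CC(C)(C)OC(=O)CC(=O)OC(C)(C)C | starting material
2 | benzyl chloromethyl ether | ClCOCc1ccccc1 | starting material
3 | di-tert-butyl 2-(benzyloxymethyl)malonate | CC(C)(C)OC(=O)C(COCc1ccccc1)C(=O)OC(C)(C)C | intermediate
4 | 2-(benzyloxymethyl)malonic acid | OC(=O)C(COCc1ccccc1)C(=O)O | intermediate
5 | 2-(benzyloxymethyl)malonyl dichloride | ClC(=O)C(COCc1ccccc1)C(Cl)=O | intermediate
6 | allyl acetoacetate | CC(=O)CC(=O)OCC=C | starting material
7 | allyl 3-(benzyloxymethyl)-4-hydroxy-6-methyl-2-oxo-2H-pyran-5-carboxylate | CC1=C(C(=O)OCC=C)C(O)=C(COCc2ccccc2)C(=O)O1 | intermediate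
8 | allyl 3-(benzyloxymethyl)-4-methoxy-6-methyl-2-oxo-2H-pyran-5-carboxylate | CC1=C(C(=O)OCC=C)C(OC)=C(COCc2ccccc2)C(=O)O1 | intermediate
9 | 1,1-dimethoxyethene | C=C(OC)OC | starting material
10 | allyl 4-(benzyloxymethyl)-5,8,8-trimethoxy-1-methyl-3-oxo-2-oxabicyclo[2.2.2]oct-5-ene-6-carboxylate (racemic, one enantiomer drawn) | C[C@]12OC(=O)[C@](COCc3ccccc3)(C(OC)=C1C(=O)OCC=C)C(OC)(OC)C2 | intermediate
11 | allyl 5-(benzyloxymethyl)-4,4,6-trimethoxy-2-methylcyclohexa-1,5-diene-1-carboxylate | CC1=C(C(=O)OCC=C)C(OC)=C(COCc2ccccc2)C(OC)(OC)C1 | intermediate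
12 | allyl 3-(benzyloxymethyl)-2,4-dimethoxy-6-methylbenzoate | COc1cc(C)c(C(=O)OCC=C)c(OC)c1COCc2ccccc2 | intermediate
13 | 3-(benzyloxymethyl)-2,4-dimethoxy-6-methylbenzoic acid | COc1cc(C)c(C(=O)O)c(OC)c1COCc2ccccc2 | intermediate
14 | methyl 2,4-dihydroxy-3,6-dimethylbenzoate (methyl atratate) | COC(=O)c1c(C)cc(O)c(C)c1O | starting material
15 | 2,4-dihydroxy-3,6-dimethylbenzoic acid | OC(=O)c1c(C)cc(O)c(C)c1O | intermediate
16 | benzyl 2,4-dihydroxy-3,6-dimethylbenzoate | O=C(OCc1ccccc1)c2c(C)cc(O)c(C)c2O | intermediate
17 | 3-(benzyloxymethyl)-2,4-dimethoxy-6-methylbenzoyl chloride | COc1cc(C)c(C(Cl)=O)c(OC)c1COCc2ccccc2 | intermediate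
18 | benzyl 4-{[3-(benzyloxymethyl)-2,4-dimethoxy-6-methylbenzoyl]oxy}-2-hydroxy-3,6-dimethylbenzoate | COc1cc(C)c(C(=O)Oc2cc(C)c(C(=O)OCc3ccccc3)c(O)c2C)c(OC)c1COCc4ccccc4 | intermediate
19 | 2-hydroxy-4-{[3-(hydroxymethyl)-2,4-dimethoxy-6-methylbenzoyl]oxy}-3,6-dimethylbenzoic acid | COc1cc(C)c(C(=O)Oc2cc(C)c(C(=O)O)c(O)c2C)c(OC)c1CO | target

**Step count**

Total: 11 steps (7 to ring A acid 13, 2 to ring B ester 16, 2 after convergence).
Longest linear sequence: 9 steps (steps 1–7, 10, 11).

**Steps most likely to fail, with fallbacks**

Step 6. The cycloaddition to a fully substituted diene carrying a C4 methoxy donor may be too slow, so that thermal oligomerisation or adventitious hydrolysis of the ketene acetal consumes the dienophile first. The fallback removes the donor during the cycloaddition and restores it afterwards. It sets out from 7: Ac2O and pyridine in CH2Cl2 at 0 °C should give allyl 4-acetoxy-3-(benzyloxymethyl)-6-methyl-2-oxo-2H-pyran-5-carboxylate F1, a more electron-poor diene. Heating F1 with 9 in toluene (sealed tube, about 110 °C), with the same loss of CO2 and methanol, should give allyl 2-acetoxy-3-(benzyloxymethyl)-4-methoxy-6-methylbenzoate F2. Brief K2CO3 in MeOH at 0 °C should remove the acetate and give allyl 3-(benzyloxymethyl)-2-hydroxy-4-methoxy-6-methylbenzoate F3, the hindered allyl benzoate resisting methanolysis. Methylation of the phenol with MeI and K2CO3 in DMF returns to the route at 12.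

Step 4. Under the HCl evolved, benzyl alcohol may be lost from the β-benzyloxy acid chloride or from the hydroxypyrone, and ketene-type self-condensation of the substituted malonyl chloride may outrun the double acylation. The fallback forms the pyrone ring without the C3 substituent and adds the CH2OBn carbon afterwards. It sets out from 6: condensation with commercial malonyl dichloride (CH2Cl2, rt) should give allyl 4-hydroxy-6-methyl-2-oxo-2H-pyran-5-carboxylate F4. A Mannich reaction at the nucleophilic C3 with bis(dimethylamino)methane in MeCN at rt should give allyl 3-[(dimethylamino)methyl]-4-hydroxy-6-methyl-2-oxo-2H-pyran-5-carboxylate F5. Heating F5 in benzyl alcohol (about 110 °C, N2 stream to carry off dimethylamine) should exchange the amine for benzyl alcohol through the 3-methylene-pyrandione (quinone-methide-type) intermediate and return to the route at 7.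

Step 11. Hydrogenolysis may cleave the ether on the ring A side, or reduce the liberated electron-rich benzylic alcohol further during the longer exposure the ether needs, leaving a methyl group at C3 of ring A. The fallback takes the benzyl ether off oxidatively, using the dimethoxybenzyl character of ring A, and keeps hydrogen only for the fast ester cleavage. It sets out from 18: DDQ in CH2Cl2/pH 7 buffer at rt should abstract hydride at the ring A benzylic carbon and, after hydrolysis, give benzyl 4-[(3-formyl-2,4-dimethoxy-6-methylbenzoyl)oxy]-2-hydroxy-3,6-dimethylbenzoate F6 and benzyl alcohol. NaBH4 in THF/EtOH at −10 °C should reduce the aldehyde to benzyl 2-hydroxy-4-{[3-(hydroxymethyl)-2,4-dimethoxy-6-methylbenzoyl]oxy}-3,6-dimethylbenzoate F7 without touching the hindered esters. A short hydrogenolysis (H2, 10% Pd/C, EtOAc, rt) then removes only the benzyl ester and arrives at 19.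

**Further compounds**

F1 | step 6 | allyl 4-acetoxy-3-(benzyloxymethyl)-6-methyl-2-oxo-2H-pyran-5-carboxylate | CC1=C(C(=O)OCC=C)C(OC(C)=O)=C(COCc2ccccc2)C(=O)O1
F2 | step 6 | allyl 2-acetoxy-3-(benzyloxymethyl)-4-methoxy-6-methylbenzoate | COc1cc(C)c(C(=O)OCC=C)c(OC(C)=O)c1COCc2ccccc2
F3 | step 6 | allyl 3-(benzyloxymethyl)-2-hydroxy-4-methoxy-6-methylbenzoate | COc1cc(C)c(C(=O)OCC=C)c(O)c1COCc2ccccc2
F4 | step 4 | allyl 4-hydroxy-6-methyl-2-oxo-2H-pyran-5-carboxylate | CC1=C(C(=O)OCC=C)C(O)=CC(=O)O1
F5 | step 4 | allyl 3-[(dimethylamino)methyl]-4-hydroxy-6-methyl-2-oxo-2H-pyran-5-carboxylate | CC1=C(C(=O)OCC=C)C(O)=C(CN(C)C)C(=O)O1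
F6 | step 11 | benzyl 4-[(3-formyl-2,4-dimethoxy-6-methylbenzoyl)oxy]-2-hydroxy-3,6-dimethylbenzoate | COc1cc(C)c(C(=O)Oc2cc(C)c(C(=O)OCc3ccccc3)c(O)c2C)c(OC)c1C=O
F7 | step 11 | benzyl 2-hydroxy-4-{[3-(hydroxymethyl)-2,4-dimethoxy-6-methylbenzoyl]oxy}-3,6-dimethylbenzoate | COc1cc(C)c(C(=O)Oc2cc(C)c(C(=O)OCc3ccccc3)c(O)c2C)c(OC)c1CO
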